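The route rests on taking apart the quinone ring of the upper naphthazarin unit (C1'–C2'–C3'–C4'–C4a'–C8a'). It divides into an alkyne (C2'≡C3', carrying the lower naphthalene and the methyl group), one CO ligand (C1') and a 2,5-dimethoxyphenyl Fischer carbene (C4', C4a', C8a'). A single Dötz benzannulation forms three C–C bonds and closes this ring, and the oxidative work-up unveils both quinones. The step exploits the identical oxygen substituents at C5' and C8' of the adjoining benzenoid ring. They make C1' and C4' equivalent, so both alkyne-insertion regioisomers give one quinone. The precursor is an open propynyl-tetramethoxynaphthalene derived from 8-chloro-7-methyljuglone, whose chlorine marks C8.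

Key step: step 7

Assumption: the SMILES fixes no configuration at the hindered C8–C2' axis, so the racemic atropisomer is the goal.
Numbering used: lower unit as a juglone (C1=O peri to C8, C4=O peri to C5–OH, OMe at C3, Me at C7). Upper unit primed, as drawn (2'-aryl-3'-methyl-5',8'-dihydroxy-1',4'-naphthoquinone).

Step 1
Reactants: 1 4-chloro-3-methylphenol; 2 maleic anhydride
Product: 3 5-chloro-8-hydroxy-6-methylnaphthalene-1,4-dione (8-chloro-7-methyljuglone)
Conditions: AlCl3, NaCl, melt, 180 °C; then aq HCl
Reagents that add atoms: none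
Why: Double Friedel–Crafts acylation (naphthazarin-type melt condensation) can only annulate across C5/C6 of 1, the single pair of adjacent free ring positions, which places OH at C5, methyl at C7 and chlorine at C8.

Step 2
Reactants: 3 5-chloro-8-hydroxy-6-methylnaphthalene-1,4-dione
Product: 5 2-bromo-5-chloro-8-hydroxy-6-methylnaphthalene-1,4-dione (bromine at C3 in juglone numbering), via trans-dibromide 4 (not isolated)
Conditions: Br2 (1 equiv), AcOH, rt; then EtOH, reflux
Reagents that add atoms: bromine, BrBr
Why: Anti addition of bromine to the quinone C2=C3 bond and dehydrobromination (addition–elimination) should remove the proton at C3, alpha to the hydrogen-bonded and more acidifying C4 carbonyl, together with bromide from C2, so that bromine stays at C3 as in the bromination of juglone itself.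

Step 3
Reactants: 5 2-bromo-5-chloro-8-hydroxy-6-methylnaphthalene-1,4-dione
Product: 6 5-chloro-8-hydroxy-2-methoxy-6-methylnaphthalene-1,4-dione
Conditions: NaOMe (2.2 equiv), MeOH, 0 °C to rt; then aq HCl
Reagents that add atoms: sodium methoxide, [Na+].[O-]C
Why: Addition–elimination on a haloquinone (vinylogous acyl substitution) should occur at C3 because in base the C5 phenoxide deactivates C4=O, so methoxide attacks the bromine-bearing beta carbon of the C1 enone, while the same para phenoxide shields the C8 chloride from SNAr.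

Step 4
Reactants: 6 5-chloro-8-hydroxy-2-methoxy-6-methylnaphthalene-1,4-dione
Product: 8 5-chloro-1,2,4,8-tetramethoxy-6-methylnaphthalene, via naphthalenetriol 7 (not isolated)
Conditions: Na2S2O4, Bu4NBr, aq KOH, THF, rt; then Me2SO4
Reagents that add atoms: dimethyl sulfate, COS(=O)(=O)OC
Why: One-pot reductive methylation under phase transfer should work because dithionite reduces the quinone to hydroquinone 7 and the three phenoxides are O-methylated (Williamson type) before air can reoxidise them.

Step 5
Reactants: 8 5-chloro-1,2,4,8-tetramethoxy-6-methylnaphthalene; 9 propyne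
Product: 10 1,2,4,8-tetramethoxy-6-methyl-5-(prop-1-yn-1-yl)naphthalene
Conditions: propyne (excess), PdCl2(MeCN)2 (cat.), XPhos, Cs2CO3, MeCN, sealed tube, 90 °C
Reagents that add atoms: none
Why: Copper-free Sonogashira coupling should succeed because the bulky electron-rich biarylphosphine lets zerovalent palladium insert into the hindered, electron-rich C–Cl bond, and the slim propynyl group keeps the later bond-forming events easy.

Step 6
Reactants: 11 1,4-dimethoxybenzene; 12 Cr(CO)6
Product: 15 pentacarbonyl[(2,5-dimethoxyphenyl)(methoxy)methylidene]chromium, via aryllithium 13 (not isolated), via lithium acylchromate 14 (not isolated)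
Conditions: n-BuLi, TMEDA, Et2O, 0 °C to rt; Cr(CO)6; then MeOTf, CH2Cl2, 0 °C
Reagents that add atoms: methyl trifluoromethanesulfonate, COS(=O)(=O)C(F)(F)F
Why: Fischer carbene synthesis proceeds by methoxy-directed ortho-lithiation to 13, addition of 13 to a CO ligand of Cr(CO)6, and hard O-methylation of acylate 14 to the stable carbene complex.

Step 7
Reactants: 10 1,2,4,8-tetramethoxy-6-methyl-5-(prop-1-yn-1-yl)naphthalene; 15 pentacarbonyl[(2,5-dimethoxyphenyl)(methoxy)methylidene]chromium
Product: 18 2,8-dimethoxy-5-(5,8-dimethoxy-3-methyl-1,4-dioxo-1,4-dihydronaphthalen-2-yl)-6-methylnaphthalene-1,4-dione, via naphthol Cr(CO)3 complex 16 (not isolated), via regioisomeric naphthol Cr(CO)3 complex 17 (not isolated)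
Conditions: 15 (1.3 equiv), THF, 55 °C, under argon; then (NH4)2Ce(NO3)6 (10 equiv), MeCN/H2O, 0 °C
Reagents that add atoms: water, O
Why: This is a Dötz [3+2+1] benzannulation of an aryl(methoxy) Fischer carbene with an internal aryl alkyl alkyne, followed by the customary oxidative work-up. Thermal loss of one CO from 15 opens a site on zerovalent chromium for alkyne 10, which inserts into the Cr=C bond to give a vinylcarbene, and migratory CO insertion then gives a chromium-bound aryl vinylketene. The ring is closed by 6π electrocyclisation of that ketene onto C6 of the 2,5-dimethoxyphenyl group, its only free ortho carbon, and tautomerisation gives the 4-methoxy-1-naphthol complexes 16 and 17. The regiochemistry of insertion (bulky naphthyl next to the CO-derived carbon favoured) needs no control, because the equal methoxy groups at C5' and C8' make C1' and C4' equivalent once the oxidant has turned both into carbonyls, so 16 and 17 give the same 18; the same oxidant strips the chromium and converts the C1/C4 dimethoxy pair of the lower naphthalene into the 3-methoxyquinone, the other lower ring having no para oxygen pair. No stereocentre is formed, and the only stereogenic element, the C8–C2' axis, arises racemic. The chemoselectivity needed is benzannulation over indene or cyclobutenone formation, which a chromium methoxycarbene in an ether solvent at moderate temperature favours.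

Step 8
Reactants: 18 2,8-dimethoxy-5-(5,8-dimethoxy-3-methyl-1,4-dioxo-1,4-dihydronaphthalen-2-yl)-6-methylnaphthalene-1,4-dione
Product: 20 8'-hydroxy-3-methoxyisodiospyrin, via tris(dichloroboryl) ether 19 (not isolated)
Conditions: BCl3 (6 equiv), CH2Cl2, −78 to 0 °C; then MeOH
Reagents that add atoms: none
Why: Chelation-controlled Lewis-acid ether cleavage should be selective because BCl3 ties each quinone carbonyl and its peri methoxy oxygen into a six-membered chelate from which chloride removes the methyl group, whereas the C3 methoxy group could only form a strained five-membered chelate and the methanol quench would re-etherify any vinylogous acid formed.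

Compound list
1 | 4-chloro-3-methylphenol | Cc1cc(O)ccc1Cl | starting material
2 | maleic anhydride | O=C1C=CC(=O)O1 | starting material
3 | 5-chloro-8-hydroxy-6-methylnaphthalene-1,4-dione | O=C1C=CC(=O)c2c(Cl)c(C)cc(O)c12 | intermediate
4 | trans-2,3-dibromo-5-chloro-8-hydroxy-6-methyl-2,3-dihydronaphthalene-1,4-dione (racemic, one enantiomer drawn) | O=C1[C@H](Br)[C@@H](Br)C(=O)c2c(Cl)c(C)cc(O)c12 | intermediate
5 | 2-bromo-5-chloro-8-hydroxy-6-methylnaphthalene-1,4-dione | O=C1C(Br)=CC(=O)c2c(Cl)c(C)cc(O)c12 | intermediate
6 | 5-chloro-8-hydroxy-2-methoxy-6-methylnaphthalene-1,4-dione | COC1=CC(=O)c2c(Cl)c(C)cc(O)c2C1=O | intermediate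
7 | 8-chloro-3-methoxy-7-methylnaphthalene-1,4,5-triol | COc1cc(O)c2c(Cl)c(C)cc(O)c2c1O | intermediate
8 | 5-chloro-1,2,4,8-tetramethoxy-6-methylnaphthalene | COc1cc(OC)c2c(Cl)c(C)cc(OC)c2c1OC | intermediate
9 | propyne | CC#C | starting material
10 | 1,2,4,8-tetramethoxy-6-methyl-5-(prop-1-yn-1-yl)naphthalene | COc1cc(OC)c2c(C#CC)c(C)cc(OC)c2c1OC | intermediate
11 | 1,4-dimethoxybenzene | COc1ccc(OC)cc1 | starting material
12 | chromium hexacarbonyl, Cr(CO)6 | O=C=[Cr](=C=O)(=C=O)(=C=O)(=C=O)=C=O | starting material
13 | (2,5-dimethoxyphenyl)lithium | [Li]c1cc(OC)ccc1OC | intermediate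
14 | lithium pentacarbonyl[(2,5-dimethoxyphenyl)(oxido)methylidene]chromate | [Li+].[O-]C(c1cc(OC)ccc1OC)=[Cr](=C=O)(=C=O)(=C=O)(=C=O)=C=O | intermediate
15 | pentacarbonyl[(2,5-dimethoxyphenyl)(methoxy)methylidene]chromium | COC(c1cc(OC)ccc1OC)=[Cr](=C=O)(=C=O)(=C=O)(=C=O)=C=O | intermediate
16 | tricarbonylchromium η6 complex of 4,5,8-trimethoxy-3-methyl-2-(4,5,6,8-tetramethoxy-2-methylnaphthalen-1-yl)naphthalen-1-ol (Cr(CO)3 written unbonded; racemic axis) | COc1c(C)c(-c3c(C)cc(OC)c4c(OC)c(OC)cc(OC)c34)c(O)c2c(OC)ccc(OC)c12.O=C=[Cr](=C=O)=C=O | intermediate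
17 | tricarbonylchromium η6 complex of 4,5,8-trimethoxy-2-methyl-3-(4,5,6,8-tetramethoxy-2-methylnaphthalen-1-yl)naphthalen-1-ol (Cr(CO)3 written unbonded; racemic axis) | COc1c(-c3c(C)cc(OC)c4c(OC)c(OC)cc(OC)c34)c(C)c(O)c2c(OC)ccc(OC)c12.O=C=[Cr](=C=O)=C=O | intermediate
18 | 2,8-dimethoxy-5-(5,8-dimethoxy-3-methyl-1,4-dioxo-1,4-dihydronaphthalen-2-yl)-6-methylnaphthalene-1,4-dione (racemic axis) | COC1=CC(=O)c2c(C3=C(C)C(=O)c4c(OC)ccc(OC)c4C3=O)c(C)cc(OC)c2C1=O | intermediate
19 | tris(dichloroboryl) ether of 20 at O5, O5' and O8' | COC1=CC(=O)c2c(C3=C(C)C(=O)c4c(OB(Cl)Cl)ccc(OB(Cl)Cl)c4C3=O)c(C)cc(OB(Cl)Cl)c2C1=O | intermediate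
20 | 8'-hydroxy-3-methoxyisodiospyrin, 8-hydroxy-5-(5,8-dihydroxy-3-methyl-1,4-dioxo-1,4-dihydronaphthalen-2-yl)-2-methoxy-6-methylnaphthalene-1,4-dione (racemic axis) | COC1=CC(=O)c2c(C3=C(C)C(=O)c4c(O)ccc(O)c4C3=O)c(C)cc(O)c2C1=O | target

Total step count: 8. Longest linear sequence: 7 (steps 1–5, 7 and 8; step 6 runs in parallel).

Steps most likely to fail

1. Step 7.
- **Risk:** Insertion of the doubly flanked alkyne may be slower than thermal decay of the carbene complex. The vinylcarbene may also divert to five- or four-membered ring formation instead of CO insertion.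
- **Fallback:** A Moore-type cyclobutenone ring expansion that still closes the same ring last. It sets out from 8, with aryllithium 13 made as in step 6, and comes back at 18. Chloride 8 would be reductively lithiated with lithium 4,4'-di-tert-butylbiphenylide (THF, −78 °C) to the naphthyllithium F1. This adds to commercial diisopropyl squarate to give the hydroxycyclobutenone F2. Excess MeLi adds to the remaining carbonyl to give the diol F3, and conc. HCl in CH2Cl2 collapses it to the methyl(naphthyl)cyclobutenedione F4. Aryllithium 13 adds to one carbonyl to give the 4-aryl-4-hydroxycyclobutenone F5; attack at either carbonyl leads to the same quinone for the symmetry reason used in step 7. Heating in xylene should open the four-membered ring by 4π electrocyclic opening, with hydroxyl rotating outward. The resulting vinylketene closes by 6π electrocyclisation onto the free ortho carbon to give the hydroquinone F6, which (NH4)2Ce(NO3)6 in MeCN/H2O oxidises to 18.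

2. Step 5.
- **Risk:** Oxidative addition into the electron-rich C–Cl bond, flanked by the ortho methyl and the peri methoxy group, may be too slow. Hydrodechlorination or propyne oligomerisation would then take over.
- **Fallback:** The polarity is inverted and the alkyne is built by homologation. It sets out from 8 and comes back at 10. The naphthyllithium F1, made from 8 as above, would be formylated with DMF to the aldehyde F7. Corey–Fuchs olefination (CBr4, PPh3, CH2Cl2) gives the dibromoalkene F8. Treatment with n-BuLi (2 equiv, THF, −78 °C) gives the lithium acetylide F9, which MeI methylates to 10.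

3. Step 8.
- **Risk:** Competing cleavage of the quinonoid (vinylogous ester) methyl group, or incomplete cleavage of the two naphthazarin ethers, would erode the selectivity.
- **Fallback:** Exhaustive cleavage followed by selective re-etherification. It sets out from 18 and comes back at 20. Excess BBr3 (CH2Cl2, −78 °C to rt) would remove all four methyl groups to give the 3-hydroxyquinone F10. Its vinylogous carboxylic acid alone undergoes Fischer-type etherification in MeOH with catalytic HCl at reflux. The three chelated peri phenols stay inert, which gives 20.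

Further compounds
F1 | step 7 | (4,5,6,8-tetramethoxy-2-methylnaphthalen-1-yl)lithium | [Li]c1c(C)cc(OC)c2c(OC)c(OC)cc(OC)c12
F2 | step 7 | 4-hydroxy-2,3-diisopropoxy-4-(4,5,6,8-tetramethoxy-2-methylnaphthalen-1-yl)cyclobut-2-en-1-one (racemic) | CC(C)OC1=C(OC(C)C)C(O)(c2c(C)cc(OC)c3c(OC)c(OC)cc(OC)c23)C1=O
F3 | step 7 | 3,4-diisopropoxy-1-methyl-2-(4,5,6,8-tetramethoxy-2-methylnaphthalen-1-yl)cyclobut-3-ene-1,2-diol (relative configuration uncontrolled and lost in the next operation) | CC(C)OC1=C(OC(C)C)C(C)(O)C1(O)c1c(C)cc(OC)c2c(OC)c(OC)cc(OC)c12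
F4 | step 7 | 3-methyl-4-(4,5,6,8-tetramethoxy-2-methylnaphthalen-1-yl)cyclobut-3-ene-1,2-dione | CC1=C(c2c(C)cc(OC)c3c(OC)c(OC)cc(OC)c23)C(=O)C1=O
F5 | step 7 | 4-(2,5-dimethoxyphenyl)-4-hydroxy-3-methyl-2-(4,5,6,8-tetramethoxy-2-methylnaphthalen-1-yl)cyclobut-2-en-1-one (racemic) | CC1=C(c2c(C)cc(OC)c3c(OC)c(OC)cc(OC)c23)C(=O)C1(O)c1cc(OC)ccc1OC
F6 | step 7 | 5,8-dimethoxy-2-methyl-3-(4,5,6,8-tetramethoxy-2-methylnaphthalen-1-yl)naphthalene-1,4-diol | Cc1c(O)c2c(OC)ccc(OC)c2c(O)c1-c1c(C)cc(OC)c2c(OC)c(OC)cc(OC)c12
F7 | step 5 | 4,5,6,8-tetramethoxy-2-methylnaphthalene-1-carbaldehyde | O=Cc1c(C)cc(OC)c2c(OC)c(OC)cc(OC)c12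
F8 | step 5 | 1-(2,2-dibromoethenyl)-4,5,6,8-tetramethoxy-2-methylnaphthalene | BrC(Br)=Cc1c(C)cc(OC)c2c(OC)c(OC)cc(OC)c12
F9 | step 5 | [(4,5,6,8-tetramethoxy-2-methylnaphthalen-1-yl)ethynyl]lithium | [Li]C#Cc1c(C)cc(OC)c2c(OC)c(OC)cc(OC)c12
F10 | step 8 | 2,8-dihydroxy-5-(5,8-dihydroxy-3-methyl-1,4-dioxo-1,4-dihydronaphthalen-2-yl)-6-methylnaphthalene-1,4-dione | OC1=CC(=O)c2c(C3=C(C)C(=O)c4c(O)ccc(O)c4C3=O)c(C)cc(O)c2C1=O
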